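The upper chroman is opened at O1–C2 and C2–C3, which exposes a 1,1,2-triarylethyl boronate; this is cut at C3–C1′ (ring B) and C4–C4a (ring A). The feature exploited is that upper C3 and C4 are adjacent trans methines bearing ring B on C3 and both ring A and the central arene on C4. One palladium-catalysed conjunctive coupling joins three fragments, forms both bonds and sets both stereocentres by anti addition across an E alkene. Its precursor is the boron ate complex made from the (E)-styrenyl boronate of the central arene, which already carries the (R)-configured lower chroman, and the ring B aryllithium; the ring A aryl triflate is the electrophile.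

Key step: step 16

Remark 1: β-substituted alkenyl pinacol boronates tend to divert to direct Suzuki-type coupling in this reaction class, so boron is re-esterified with cis-1,2-dimethylacenaphthylene-1,2-diol ("mac") before the key step; the carbon skeleton, the bonds formed and the stereochemical course are unchanged, and the pinacol ester itself appears on the way.

Remark 2: bromination of the free phenol in step 1 is assumed to go para to the hydroxyl group; for both chiral catalysts the ligand antipode is the one that gives the descriptors written.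

Step 1
Reactants: 1 3-hydroxy-5-methoxybenzaldehyde
Product: 2 2-bromo-5-hydroxy-3-methoxybenzaldehyde
Conditions: NBS, MeCN, −10 °C → rt
Reagents that add atoms: N-bromosuccinimide, O=C1CCC(=O)N1Br
Why: Electrophilic aromatic bromination; the free phenol is the strongest director and should send bromine para to itself, onto the carbon between CHO and OMe.

Step 2
Reactants: 2 2-bromo-5-hydroxy-3-methoxybenzaldehyde
Product: 3 5-(benzyloxy)-2-bromo-3-methoxybenzaldehyde
Conditions: BnBr, K2CO3, DMF, rt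
Reagents that add atoms: benzyl bromide, BrCc1ccccc1
Why: Williamson etherification of the phenoxide; nothing else in the molecule is alkylated under these conditions.

Step 3
Reactants: 3 5-(benzyloxy)-2-bromo-3-methoxybenzaldehyde
Product: 5 2-[5-(benzyloxy)-2-bromo-3-methoxyphenyl]acetic acid, via trichloromethyl carbinol 4 (not isolated)
Conditions: Cl3CCO2Na, Cl3CCO2H, DMF, rt; then NaBH4, NaOH, t-BuOH, 55 °C; aq. HCl work-up
Reagents that add atoms: sodium trichloroacetate, [Na+].[O-]C(=O)C(Cl)(Cl)Cl; sodium hydroxide, [Na+].[OH-]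
Why: Trichloromethide addition followed by Jocic-type one-carbon homologation: the alkoxide closes to a gem-dichloroepoxide, hydride opens it at the benzylic carbon and the resulting acyl chloride is hydrolysed, while aryl bromide and benzyl ether are inert.

Step 4
Reactants: 5 2-[5-(benzyloxy)-2-bromo-3-methoxyphenyl]acetic acid; 6 4-(benzyloxy)-2-hydroxybenzaldehyde
Product: 7 7-(benzyloxy)-3-[5-(benzyloxy)-2-bromo-3-methoxyphenyl]-2H-chromen-2-one
Conditions: Ac2O, Et3N, 110 °C
Reagents that add atoms: none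
Why: Perkin–Oglialoro condensation; the mixed-anhydride enolate of the arylacetic acid condenses with the salicylaldehyde and the phenol lactonises to the 3-arylcoumarin.

Step 5
Reactants: 7 7-(benzyloxy)-3-[5-(benzyloxy)-2-bromo-3-methoxyphenyl]-2H-chromen-2-one
Product: 8 (Z)-3-[4-(benzyloxy)-2-hydroxyphenyl]-2-[5-(benzyloxy)-2-bromo-3-methoxyphenyl]prop-2-en-1-ol
Conditions: i-Bu2AlH (4 equiv), CH2Cl2, −78 → 0 °C; aq. potassium sodium tartrate
Reagents that add atoms: none
Why: 1,2-Reduction of the unsaturated lactone through the lactol to the allylic alcohol and the phenol; the Z geometry is inherited from the ring and the aryl bromide is not reduced.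

Step 6
Reactants: 8 (Z)-3-[4-(benzyloxy)-2-hydroxyphenyl]-2-[5-(benzyloxy)-2-bromo-3-methoxyphenyl]prop-2-en-1-ol
Product: 9 7-(benzyloxy)-3-[5-(benzyloxy)-2-bromo-3-methoxyphenyl]-2H-chromene
Conditions: PPh3, DIAD, THF, 0 °C → rt
Reagents that add atoms: none
Why: Intramolecular Mitsunobu etherification; the phenol displaces the activated primary allylic alcohol in a six-membered closure.

Step 7
Reactants: 9 7-(benzyloxy)-3-[5-(benzyloxy)-2-bromo-3-methoxyphenyl]-2H-chromene
Product: 10 (3R)-7-(benzyloxy)-3-[5-(benzyloxy)-2-bromo-3-methoxyphenyl]chromane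
Conditions: [Ir(cod)(L)]B[3,5-(CF3)2C6H3]4 (2 mol%; L = one antipode of 4-tert-butyl-2-[2-(diphenylphosphanyl)phenyl]-4,5-dihydrooxazole), H2 (50 bar), CH2Cl2, rt
Reagents that add atoms: none
Why: Iridium-catalysed asymmetric hydrogenation of a trisubstituted cyclic aryl alkene, a reaction type established for 3-aryl-2H-chromenes; the chiral P,N ligand selects the alkene face that gives (R) at C3, and aryl bromide and benzyl ethers are inert to this homogeneous catalyst.

Step 8
Reactants: 10 (3R)-7-(benzyloxy)-3-[5-(benzyloxy)-2-bromo-3-methoxyphenyl]chromane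
Product: 12 4-(benzyloxy)-2-[(3R)-7-(benzyloxy)chroman-3-yl]-6-methoxybenzaldehyde, via aryllithium 11 (not isolated)
Conditions: n-BuLi, THF, −78 °C; then DMF, −78 °C → rt
Reagents that add atoms: N,N-dimethylformamide, CN(C)C=O
Why: Bromine–lithium exchange and formylation with DMF; exchange at −78 °C outruns benzylic deprotonation and the C3 stereocentre is not acidic.

Step 9
Reactants: 12 4-(benzyloxy)-2-[(3R)-7-(benzyloxy)chroman-3-yl]-6-methoxybenzaldehyde
Product: 13 2-[(E)-2-{4-(benzyloxy)-2-[(3R)-7-(benzyloxy)chroman-3-yl]-6-methoxyphenyl}ethenyl]-4,4,5,5-tetramethyl-1,3,2-dioxaborolane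
Conditions: CH2(Bpin)2, lithium 2,2,6,6-tetramethylpiperidide, THF, 0 °C; then 12, −78 °C → rt
Reagents that add atoms: bis(4,4,5,5-tetramethyl-1,3,2-dioxaborolan-2-yl)methane, CC1(C)OB(CB2OC(C)(C)C(C)(C)O2)OC1(C)C
Why: Boron–Wittig olefination; the α-boryl carbanion adds to the hindered aldehyde and syn boron–oxygen elimination should give the E alkenyl boronate.

Step 10
Reactants: 14 acenaphthoquinone
Product: 15 cis-1,2-dimethyl-1,2-dihydroacenaphthylene-1,2-diol (meso "mac" diol)
Conditions: AlMe3, toluene, 0 °C → rt; aq. HCl work-up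
Reagents that add atoms: trimethylaluminium, C[Al](C)C
Why: Double 1,2-addition of methyl to the 1,2-diketone; the second methyl is delivered to the chelated aluminium alkoxide, so the cis diol should predominate and is purified by crystallisation.

Step 11
Reactants: 13 styrenyl pinacol boronate; 15 cis-1,2-dimethyl-1,2-dihydroacenaphthylene-1,2-diol
Product: 17 (E)-styrenyl mac boronate (boronic acid 16 esterified through both oxygens of diol 15), via styrenylboronic acid 16 (not isolated)
Conditions: NaIO4, NH4OAc, acetone/H2O, rt; extraction; then 15, MgSO4, CH2Cl2, rt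
Reagents that add atoms: none
Why: Periodate cleavage of the pinacol unit frees the boronic acid, which condenses with the rigid cis-diol (boronic ester exchange); the alkene geometry is not touched.

Step 12
Reactants: 6 4-(benzyloxy)-2-hydroxybenzaldehyde
Product: 18 4-(benzyloxy)-2-[(tert-butyldimethylsilyl)oxy]benzaldehyde
Conditions: TBSCl, imidazole, DMF, rt
Reagents that add atoms: tert-butyldimethylsilyl chloride, CC(C)(C)[Si](C)(C)Cl
Why: Silylation of the phenol; this oxygen later becomes O1 of the upper chroman and must stay distinguishable from the ring B acetals.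

Step 13
Reactants: 18 4-(benzyloxy)-2-[(tert-butyldimethylsilyl)oxy]benzaldehyde
Product: 20 4-(benzyloxy)-2-[(tert-butyldimethylsilyl)oxy]phenol, via aryl formate 19 (not isolated)
Conditions: mCPBA, CH2Cl2, 0 °C → rt; aq. Na2S2O3 wash; then MeOH, NaHCO3, 0 °C
Reagents that add atoms: 3-chloroperbenzoic acid, OOC(=O)c1cccc(Cl)c1
Why: Baeyer–Villiger oxidation in which the electron-rich aryl group migrates; the formate is methanolysed under near-neutral conditions so that the silyl group does not move to the new phenol.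

Step 14
Reactants: 20 4-(benzyloxy)-2-[(tert-butyldimethylsilyl)oxy]phenol
Product: 21 4-(benzyloxy)-2-[(tert-butyldimethylsilyl)oxy]phenyl trifluoromethanesulfonate
Conditions: Tf2O, pyridine, CH2Cl2, −20 → 0 °C
Reagents that add atoms: trifluoromethanesulfonic anhydride, O=S(=O)(OS(=O)(=O)C(F)(F)F)C(F)(F)F
Why: O-Sulfonylation of the phenol; weak base and low temperature keep the phenoxide concentration low, which suppresses 1,2-silyl migration.

Step 15
Reactants: 22 3-methoxycatechol
Product: 23 1-methoxy-2,3-bis(methoxymethoxy)benzene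
Conditions: MOMCl, i-Pr2NEt, CH2Cl2, 0 °C → rt
Reagents that add atoms: chloromethyl methyl ether, COCCl
Why: O-Alkylation of both phenols to methoxymethyl acetals, which later direct the lithiation and survive organolithium, fluoride and Mitsunobu conditions.

Step 16
Reactants: 23 1-methoxy-2,3-bis(methoxymethoxy)benzene; 17 (E)-styrenyl mac boronate; 21 4-(benzyloxy)-2-[(tert-butyldimethylsilyl)oxy]phenyl trifluoromethanesulfonate
Product: 26 mac boronate of (1R,2S)-2-{4-(benzyloxy)-2-[(tert-butyldimethylsilyl)oxy]phenyl}-2-{4-(benzyloxy)-2-[(3R)-7-(benzyloxy)chroman-3-yl]-6-methoxyphenyl}-1-[4-methoxy-2,3-bis(methoxymethoxy)phenyl]ethylboronic acid, via ring B aryllithium 24 (not isolated), via lithium borate complex 25 (not isolated)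
Conditions: 23, n-BuLi (0.95 equiv), THF, 0 °C; then 17, −78 °C → rt; then 21, Pd(OAc)2 (5 mol%), one antipode of 1,1'-bis[bis(4-methoxy-3,5-dimethylphenyl)phosphino]-2,2'-bis[α-(dimethylamino)benzyl]ferrocene (MandyPhos type, 6 mol%), THF, 60 °C
Reagents that add atoms: none
Why: Ortho-lithiation of 23 next to the outer acetal gives halide-free 24, which adds to boron to form 25; zerovalent palladium inserts into the C–O bond of triflate 21, the cationic arylpalladium species (divalent palladium) binds the alkene of 25, the ring B aryl group on boron moves to the adjacent carbon (C3) on the face opposite the metal while palladium bonds to C4, and reductive elimination makes C4–C4a. The closest known reaction is the enantioselective conjunctive cross-coupling of β-substituted alkenyl boron ate complexes with aryl triflates. No ring closes. C3 is set by the stereospecific anti 1,2-shift and C4 by the alkene face that the chiral bisphosphine lets palladium take, so the E geometry translates into the (1R,2S) anti adduct, with the ligand antipode chosen to work with the resident (R) centre. The step needs the metallate shift to beat direct transmetallation (Suzuki-type coupling) and β-hydride elimination: the bulky mac ligand shields the boron oxygens, the bidentate ligand leaves no open site, and the triflate together with halide-free 24 keeps palladium cationic.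

Step 17
Reactants: 26 conjunctive coupling product (secondary mac boronate)
Product: 28 (2R,3S)-3-{4-(benzyloxy)-2-[(tert-butyldimethylsilyl)oxy]phenyl}-3-{4-(benzyloxy)-2-[(3R)-7-(benzyloxy)chroman-3-yl]-6-methoxyphenyl}-2-[4-methoxy-2,3-bis(methoxymethoxy)phenyl]propan-1-ol, via homologated mac boronate 27 (not isolated)
Conditions: BrCH2Cl, n-BuLi, THF, −78 °C → rt; then NaOH, H2O2, THF/H2O, 0 °C
Reagents that add atoms: bromochloromethane, ClCBr; hydrogen peroxide, OO
Why: Matteson homologation then oxidation; LiCH2Cl adds to boron, the secondary benzylic carbon migrates with retention as chloride leaves, and the primary C–B bond is oxidised, so C3 keeps its configuration (partial silyl loss here would be harmless because the next step removes that group).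

Step 18
Reactants: 28 silyl-protected primary alcohol
Product: 29 (2R,3S)-3-[4-(benzyloxy)-2-hydroxyphenyl]-3-{4-(benzyloxy)-2-[(3R)-7-(benzyloxy)chroman-3-yl]-6-methoxyphenyl}-2-[4-methoxy-2,3-bis(methoxymethoxy)phenyl]propan-1-ol
Conditions: Bu4NF, THF, 0 °C
Reagents that add atoms: none
Why: Fluoride cleavage of the aryl silyl ether; acetals and benzyl ethers are stable, so only the ring A phenol is freed.

Step 19
Reactants: 29 phenol–primary alcohol
Product: 30 (3R,4S)-7-(benzyloxy)-4-{4-(benzyloxy)-2-[(3R)-7-(benzyloxy)chroman-3-yl]-6-methoxyphenyl}-3-[4-methoxy-2,3-bis(methoxymethoxy)phenyl]chromane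
Conditions: PPh3, DIAD, THF, 0 °C → rt
Reagents that add atoms: none
Why: Intramolecular Mitsunobu etherification at the primary carbon (6-exo-tet), so no stereocentre is touched and the trans-3,4-diaryl chroman results; ring B has no free phenol that could close a five-membered ether instead.

Step 20
Reactants: 30 fully protected target
Product: 31 3-[(3R,4S)-7-(benzyloxy)-4-{4-(benzyloxy)-2-[(3R)-7-(benzyloxy)chroman-3-yl]-6-methoxyphenyl}chroman-3-yl]-6-methoxybenzene-1,2-diol
Conditions: HCl (3 M in MeOH), THF, 45 °C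
Reagents that add atoms: none
Why: Acid-catalysed acetal exchange removes both methoxymethyl groups as dimethoxymethane, so no formaldehyde equivalent is left to attack the electron-rich rings; benzyl ethers and both chromans are stable.

Step 21
Reactants: 31 tris(benzyl ether)
Product: 32 3-[(3R,4S)-7-hydroxy-4-{4-hydroxy-2-[(3R)-7-hydroxychroman-3-yl]-6-methoxyphenyl}chroman-3-yl]-6-methoxybenzene-1,2-diol (CNP0227211.1)
Conditions: H2 (1 atm), Pd/C (10%), EtOAc/MeOH, rt
Reagents that add atoms: none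
Why: Hydrogenolysis of the three benzyl ethers under neutral conditions; no stereocentre is affected and the air-sensitive polyphenol is obtained by filtration.

Compound list

1 | 3-hydroxy-5-methoxybenzaldehyde | COc1cc(O)cc(C=O)c1 | starting material
2 | 2-bromo-5-hydroxy-3-methoxybenzaldehyde | COc1cc(O)cc(C=O)c1Br | intermediate
3 | 5-(benzyloxy)-2-bromo-3-methoxybenzaldehyde | COc1cc(OCc2ccccc2)cc(C=O)c1Br | intermediate
4 | 1-[5-(benzyloxy)-2-bromo-3-methoxyphenyl]-2,2,2-trichloroethanol (racemic, not isolated) | COc1cc(OCc2ccccc2)cc(C(O)C(Cl)(Cl)Cl)c1Br | intermediate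
5 | 2-[5-(benzyloxy)-2-bromo-3-methoxyphenyl]acetic acid | COc1cc(OCc2ccccc2)cc(CC(=O)O)c1Br | intermediate
6 | 4-(benzyloxy)-2-hydroxybenzaldehyde | O=Cc1ccc(OCc2ccccc2)cc1O | starting material
7 | 7-(benzyloxy)-3-[5-(benzyloxy)-2-bromo-3-methoxyphenyl]-2H-chromen-2-one | COc1cc(OCc2ccccc2)cc(C2=Cc3ccc(OCc4ccccc4)cc3OC2=O)c1Br | intermediate
8 | (Z)-3-[4-(benzyloxy)-2-hydroxyphenyl]-2-[5-(benzyloxy)-2-bromo-3-methoxyphenyl]prop-2-en-1-ol | COc1cc(OCc2ccccc2)cc(/C(CO)=C/c2ccc(OCc3ccccc3)cc2O)c1Br | intermediate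
9 | 7-(benzyloxy)-3-[5-(benzyloxy)-2-bromo-3-methoxyphenyl]-2H-chromene | COc1cc(OCc2ccccc2)cc(C2=Cc3ccc(OCc4ccccc4)cc3OC2)c1Br | intermediate
10 | (3R)-7-(benzyloxy)-3-[5-(benzyloxy)-2-bromo-3-methoxyphenyl]chromane | COc1cc(OCc2ccccc2)cc([C@@H]2COc3cc(OCc4ccccc4)ccc3C2)c1Br | intermediate
11 | {4-(benzyloxy)-2-[(3R)-7-(benzyloxy)chroman-3-yl]-6-methoxyphenyl}lithium (not isolated) | COc1cc(OCc2ccccc2)cc([C@@H]2COc3cc(OCc4ccccc4)ccc3C2)c1[Li] | intermediate
12 | 4-(benzyloxy)-2-[(3R)-7-(benzyloxy)chroman-3-yl]-6-methoxybenzaldehyde | COc1cc(OCc2ccccc2)cc([C@@H]2COc3cc(OCc4ccccc4)ccc3C2)c1C=O | intermediate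
13 | 2-[(E)-2-{4-(benzyloxy)-2-[(3R)-7-(benzyloxy)chroman-3-yl]-6-methoxyphenyl}ethenyl]-4,4,5,5-tetramethyl-1,3,2-dioxaborolane | CC1(C)OB(/C=C/c2c(OC)cc(OCc3ccccc3)cc2[C@@H]2COc3cc(OCc4ccccc4)ccc3C2)OC1(C)C | intermediate
14 | acenaphthoquinone | O=C1C(=O)c2cccc3cccc1c23 | starting material
15 | cis-1,2-dimethyl-1,2-dihydroacenaphthylene-1,2-diol (meso, "mac" diol) | C[C@@]1(O)c2cccc3cccc(c23)[C@]1(C)O | intermediate
16 | [(E)-2-{4-(benzyloxy)-2-[(3R)-7-(benzyloxy)chroman-3-yl]-6-methoxyphenyl}ethenyl]boronic acid (not isolated) | COc1cc(OCc2ccccc2)cc([C@@H]2COc3cc(OCc4ccccc4)ccc3C2)c1/C=C/B(O)O | intermediate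
17 | (E)-styrenyl mac boronate: cyclic ester of boronic acid 16 with diol 15 | COc1cc(OCc2ccccc2)cc([C@@H]2COc3cc(OCc4ccccc4)ccc3C2)c1/C=C/B1O[C@]2(C)c3cccc4cccc(c34)[C@]2(C)O1 | intermediate
18 | 4-(benzyloxy)-2-[(tert-butyldimethylsilyl)oxy]benzaldehyde | O=Cc1ccc(OCc2ccccc2)cc1O[Si](C)(C)C(C)(C)C | intermediate
19 | 4-(benzyloxy)-2-[(tert-butyldimethylsilyl)oxy]phenyl formate (not isolated) | O=COc1ccc(OCc2ccccc2)cc1O[Si](C)(C)C(C)(C)C | intermediate
20 | 4-(benzyloxy)-2-[(tert-butyldimethylsilyl)oxy]phenol | Oc1ccc(OCc2ccccc2)cc1O[Si](C)(C)C(C)(C)C | intermediate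
21 | 4-(benzyloxy)-2-[(tert-butyldimethylsilyl)oxy]phenyl trifluoromethanesulfonate | CC(C)(C)[Si](C)(C)Oc1cc(OCc2ccccc2)ccc1OS(=O)(=O)C(F)(F)F | intermediate
22 | 3-methoxycatechol | COc1cccc(O)c1O | starting material
23 | 1-methoxy-2,3-bis(methoxymethoxy)benzene | COCOc1cccc(OC)c1OCOC | intermediate
24 | [4-methoxy-2,3-bis(methoxymethoxy)phenyl]lithium (not isolated) | COc1ccc([Li])c(OCOC)c1OCOC | intermediate
25 | lithium borate (ate complex) of 17 carrying the 4-methoxy-2,3-bis(methoxymethoxy)phenyl group on boron; configuration at boron not defined (not isolated) | [Li+].COc1ccc([B-]2(/C=C/c3c(OC)cc(OCc4ccccc4)cc3[C@@H]3COc4cc(OCc5ccccc5)ccc4C3)O[C@]3(C)c4cccc5cccc(c45)[C@]3(C)O2)c(OCOC)c1OCOC | intermediate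
26 | mac boronate of (1R,2S)-2-{4-(benzyloxy)-2-[(tert-butyldimethylsilyl)oxy]phenyl}-2-{4-(benzyloxy)-2-[(3R)-7-(benzyloxy)chroman-3-yl]-6-methoxyphenyl}-1-[4-methoxy-2,3-bis(methoxymethoxy)phenyl]ethylboronic acid | COc1ccc([C@H](B2O[C@]3(C)c4cccc5cccc(c45)[C@]3(C)O2)[C@@H](c2ccc(OCc3ccccc3)cc2O[Si](C)(C)C(C)(C)C)c2c(OC)cc(OCc3ccccc3)cc2[C@@H]2COc3cc(OCc4ccccc4)ccc3C2)c(OCOC)c1OCOC | intermediate
27 | mac boronate of the (2R,3S)-configured propylboronic acid, i.e. 26 with CH2 inserted between the stereocentre and boron (not isolated) | COc1ccc([C@H](CB2O[C@]3(C)c4cccc5cccc(c45)[C@]3(C)O2)[C@@H](c2ccc(OCc3ccccc3)cc2O[Si](C)(C)C(C)(C)C)c2c(OC)cc(OCc3ccccc3)cc2[C@@H]2COc3cc(OCc4ccccc4)ccc3C2)c(OCOC)c1OCOC | intermediate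
28 | (2R,3S)-3-{4-(benzyloxy)-2-[(tert-butyldimethylsilyl)oxy]phenyl}-3-{4-(benzyloxy)-2-[(3R)-7-(benzyloxy)chroman-3-yl]-6-methoxyphenyl}-2-[4-methoxy-2,3-bis(methoxymethoxy)phenyl]propan-1-ol | COc1ccc([C@H](CO)[C@@H](c2ccc(OCc3ccccc3)cc2O[Si](C)(C)C(C)(C)C)c2c(OC)cc(OCc3ccccc3)cc2[C@@H]2COc3cc(OCc4ccccc4)ccc3C2)c(OCOC)c1OCOC | intermediate
29 | (2R,3S)-3-[4-(benzyloxy)-2-hydroxyphenyl]-3-{4-(benzyloxy)-2-[(3R)-7-(benzyloxy)chroman-3-yl]-6-methoxyphenyl}-2-[4-methoxy-2,3-bis(methoxymethoxy)phenyl]propan-1-ol | COc1ccc([C@H](CO)[C@@H](c2ccc(OCc3ccccc3)cc2O)c2c(OC)cc(OCc3ccccc3)cc2[C@@H]2COc3cc(OCc4ccccc4)ccc3C2)c(OCOC)c1OCOC | intermediate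
30 | (3R,4S)-7-(benzyloxy)-4-{4-(benzyloxy)-2-[(3R)-7-(benzyloxy)chroman-3-yl]-6-methoxyphenyl}-3-[4-methoxy-2,3-bis(methoxymethoxy)phenyl]chromane | COc1ccc([C@@H]2COc3cc(OCc4ccccc4)ccc3[C@H]2c2c(OC)cc(OCc3ccccc3)cc2[C@@H]2COc3cc(OCc4ccccc4)ccc3C2)c(OCOC)c1OCOC | intermediate
31 | 3-[(3R,4S)-7-(benzyloxy)-4-{4-(benzyloxy)-2-[(3R)-7-(benzyloxy)chroman-3-yl]-6-methoxyphenyl}chroman-3-yl]-6-methoxybenzene-1,2-diol | COc1ccc([C@@H]2COc3cc(OCc4ccccc4)ccc3[C@H]2c2c(OC)cc(OCc3ccccc3)cc2[C@@H]2COc3cc(OCc4ccccc4)ccc3C2)c(O)c1O | intermediate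
32 | 3-[(3R,4S)-7-hydroxy-4-{4-hydroxy-2-[(3R)-7-hydroxychroman-3-yl]-6-methoxyphenyl}chroman-3-yl]-6-methoxybenzene-1,2-diol (CNP0227211.1) | COc1ccc([C@@H]2COc3cc(O)ccc3[C@H]2c2c(OC)cc(O)cc2[C@@H]2COc3cc(O)ccc3C2)c(O)c1O | target

Total step count: 21.

Longest linear sequence: 16 steps (steps 1–9, 11, 16–21).

Steps most likely to fail

Step 16. The ate complex may transfer an organic group directly to palladium (plain Suzuki-type coupling) instead of undergoing the metallate shift. Alkene binding next to the doubly ortho-substituted arene may be too slow. The nearby lower chroman may erode facial selectivity. The fallback builds the C3–C4 bond by conjugate addition to an ortho-quinone methide; it sets out from phenol aldehyde 6 and bromide 10 and comes back at diol 29. Aldehyde 6 is acylated (Boc2O, DMAP, i-Pr2NEt, CH2Cl2) to the aryl tert-butyl carbonate F1. Aryllithium 24 is transmetallated (ZnCl2, THF) and coupled with ethyl bromoacetate (Ni(acac)2, PPh3) to the ethyl arylacetate F2. Aryllithium 11, made from 10 as in step 8, is added to F1 at −78 °C and the lithium enolate of F2 (LiN(SiMe3)2, THF) is then introduced. On warming, the Boc group moves to the benzylic alkoxide, the phenoxide expels tert-butyl carbonate, and the quinone methide takes up the enolate at the methide carbon. The phenoxide then lactonises onto the ester, and DBU equilibration at the α-carbon secures the trans ring. The two trans isomers are diastereomers because of the lower (R) centre and are separated by chromatography. The (3R,4S)-3,4-diaryl dihydrocoumarin F3 is reduced with LiAlH4 (THF, 0 °C) to 29.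

Step 17. Ate-complex formation at the crowded secondary benzylic boron may be slow, so the chloromethyl carbenoid may decompose before it adds, and protodeboronation may compete. The fallback replaces the one-carbon insertion by vinylation and oxidative cleavage; it sets out from boronate 26 and comes back at alcohol 28. Zweifel olefination (CH2=CHMgBr, THF; then I2, NaOMe, MeOH) should replace boron by vinyl with retention to give the (3R,4S)-triaryl butene F4. Lemieux–Johnson cleavage (OsO4 cat., NaIO4, 2,6-lutidine, dioxane/H2O) gives the α-aryl aldehyde F5, which is reduced in the same flask with NaBH4 to 28, so that the epimerisable centre is not left standing.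

Step 7. Facial discrimination may be poor or turnover may stall, because the ortho-bromo aryl ring twists out of the alkene plane. The fallback sets the stereocentre by auxiliary-controlled alkylation; it sets out from acid 5 and silyl aldehyde 18 and comes back at bromide 10. Acid 5 is activated (pivaloyl chloride, Et3N) and joined to lithiated (R)-4-benzyloxazolidin-2-one to give the N-acyl oxazolidinone F6. Aldehyde 18 is reduced (i-Bu2AlH, CH2Cl2, −78 °C) to the benzyl alcohol F7 and brominated (CBr4, PPh3) to the benzyl bromide F8. Evans alkylation of the sodium enolate of F6 (NaN(SiMe3)2, THF, −78 °C) with F8, anti to the auxiliary benzyl group, should give the (2R)-alkylated imide F9. LiBH4 cleaves the auxiliary to the silyl-protected alcohol F10, Bu4NF gives the phenol–alcohol F11, and Mitsunobu closure (PPh3, DIAD) gives 10.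

Further compounds

F1 | step 16 | 5-(benzyloxy)-2-formylphenyl tert-butyl carbonate | CC(C)(C)OC(=O)Oc1cc(OCc2ccccc2)ccc1C=O
F2 | step 16 | ethyl 2-[4-methoxy-2,3-bis(methoxymethoxy)phenyl]acetate | CCOC(=O)Cc1ccc(OC)c(OCOC)c1OCOC
F3 | step 16 | (3R,4S)-7-(benzyloxy)-4-{4-(benzyloxy)-2-[(3R)-7-(benzyloxy)chroman-3-yl]-6-methoxyphenyl}-3-[4-methoxy-2,3-bis(methoxymethoxy)phenyl]chroman-2-one | COc1ccc([C@@H]2C(=O)Oc3cc(OCc4ccccc4)ccc3[C@H]2c2c(OC)cc(OCc3ccccc3)cc2[C@@H]2COc3cc(OCc4ccccc4)ccc3C2)c(OCOC)c1OCOC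
F4 | step 17 | (3R,4S)-4-{4-(benzyloxy)-2-[(tert-butyldimethylsilyl)oxy]phenyl}-4-{4-(benzyloxy)-2-[(3R)-7-(benzyloxy)chroman-3-yl]-6-methoxyphenyl}-3-[4-methoxy-2,3-bis(methoxymethoxy)phenyl]but-1-ene | COc1ccc([C@H](C=C)[C@@H](c2ccc(OCc3ccccc3)cc2O[Si](C)(C)C(C)(C)C)c2c(OC)cc(OCc3ccccc3)cc2[C@@H]2COc3cc(OCc4ccccc4)ccc3C2)c(OCOC)c1OCOC
F5 | step 17 | (2R,3S)-3-{4-(benzyloxy)-2-[(tert-butyldimethylsilyl)oxy]phenyl}-3-{4-(benzyloxy)-2-[(3R)-7-(benzyloxy)chroman-3-yl]-6-methoxyphenyl}-2-[4-methoxy-2,3-bis(methoxymethoxy)phenyl]propanal | COc1ccc([C@H](C=O)[C@@H](c2ccc(OCc3ccccc3)cc2O[Si](C)(C)C(C)(C)C)c2c(OC)cc(OCc3ccccc3)cc2[C@@H]2COc3cc(OCc4ccccc4)ccc3C2)c(OCOC)c1OCOC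
F6 | step 7 | (4R)-4-benzyl-3-{2-[5-(benzyloxy)-2-bromo-3-methoxyphenyl]acetyl}oxazolidin-2-one | O=C(Cc1cc(OCc2ccccc2)cc(OC)c1Br)N1C(=O)OC[C@H]1Cc1ccccc1
F7 | step 7 | {4-(benzyloxy)-2-[(tert-butyldimethylsilyl)oxy]phenyl}methanol | OCc1ccc(OCc2ccccc2)cc1O[Si](C)(C)C(C)(C)C
F8 | step 7 | 4-(benzyloxy)-1-(bromomethyl)-2-[(tert-butyldimethylsilyl)oxy]benzene | BrCc1ccc(OCc2ccccc2)cc1O[Si](C)(C)C(C)(C)C
F9 | step 7 | (4R)-4-benzyl-3-[(2R)-3-{4-(benzyloxy)-2-[(tert-butyldimethylsilyl)oxy]phenyl}-2-[5-(benzyloxy)-2-bromo-3-methoxyphenyl]propanoyl]oxazolidin-2-one | O=C([C@H](Cc1ccc(OCc2ccccc2)cc1O[Si](C)(C)C(C)(C)C)c1cc(OCc2ccccc2)cc(OC)c1Br)N1C(=O)OC[C@H]1Cc1ccccc1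
F10 | step 7 | (2R)-3-{4-(benzyloxy)-2-[(tert-butyldimethylsilyl)oxy]phenyl}-2-[5-(benzyloxy)-2-bromo-3-methoxyphenyl]propan-1-ol | OC[C@H](Cc1ccc(OCc2ccccc2)cc1O[Si](C)(C)C(C)(C)C)c1cc(OCc2ccccc2)cc(OC)c1Br
F11 | step 7 | (2R)-3-[4-(benzyloxy)-2-hydroxyphenyl]-2-[5-(benzyloxy)-2-bromo-3-methoxyphenyl]propan-1-ol | OC[C@H](Cc1ccc(OCc2ccccc2)cc1O)c1cc(OCc2ccccc2)cc(OC)c1Br
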